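**Plan**
- Cuts: (a) the aryl–C2 bond of the tetrahydrofuran (aryllithium + lactone carbonyl; the C2–H and C3–H bonds are added last by hydrogenation); (b) in each dihydrobenzofuran the C3–C3a bond, traced back to the C4–C4a bond of a 2-arylchroman-4-one; (c) the C2–aryl bond of each flavanone (arylboronic acid + 6-bromo-8-methoxychromone).
- Enabling feature: in the terminal 2-aryl-3-(hydroxymethyl)-2,3-dihydrobenzofuran, C3 carries both arene carbon C3a and the exocyclic CH2OH carbon. This is the footprint of a 1,2-shift of C4a from C4 to C3 in the six-membered ring O1–C2–C3–C4–C4a–C8a of a flavanone, whose carbonyl carbon C4 is pushed out of the ring and becomes the CH2OH carbon.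
- Forward: chromone → (S)-flavanone → ring contraction (terminal dihydrobenzofuran) → borylation → (R)-flavanone → second contraction (middle dihydrobenzofuran) → aryllithium addition to an (R)-β-benzyl-γ-butyrolactone → 4,5-dihydrofuran → all-cis tetrahydrofuran → desilylation.
- Stereochemistry: flavanone C2 centres by ligand-controlled Pd conjugate addition (enantiomeric ligands for the two units); each dihydrobenzofuran C3 trans to C2 by the contraction; the benzyl-bearing carbon from (R)-epichlorohydrin; tetrahydrofuran C2 and C3 by syn hydrogenation anti to the benzyl group.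
- All five hydroxyl groups travel as triisopropylsilyl ethers and are released together by fluoride.

Key step: step 6

Remark: TIPS = triisopropylsilyl; "Ar" in names = 3-methoxy-4-(TIPS-oxy)phenyl.
Assumption: with (S)-t-BuPyOx the Pd-catalysed addition to the chromone is taken to give the 2R flavanone (same face as in the 3-methylcyclohexenone series), so the (R)-ligand is used in step 5 and the (S)-ligand in step 8; if the sense is the reverse, the two ligands are exchanged.

**Step 1**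
Reactants: 1 1-(2-hydroxy-3-methoxyphenyl)ethan-1-one
Product: 2 1-(5-bromo-2-hydroxy-3-methoxyphenyl)ethan-1-one
Conditions: NBS, MeCN, 0 → 20 °C
Reagents that add atoms: N-bromosuccinimide, BrN1C(=O)CCC1=O
Why: Electrophilic aromatic bromination goes para to the phenol OH (C5), whose two ortho positions carry the acetyl and methoxy groups.

**Step 2**
Reactants: 2 1-(5-bromo-2-hydroxy-3-methoxyphenyl)ethan-1-one
Product: 4 6-bromo-8-methoxy-4H-chromen-4-one, via enaminone 3 (not isolated)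
Conditions: Me2NCH(OMe)2, PhMe, 100 °C; then conc. HCl, CH2Cl2, 40 °C
Reagents that add atoms: N,N-dimethylformamide dimethyl acetal, COC(OC)N(C)C
Why: Condensation of the methyl ketone to the enaminone and acid-promoted addition–elimination of the phenol with loss of dimethylamine is the standard chromone synthesis.

**Step 3**
Reactants: 5 4-bromo-2-methoxyphenol
Product: 6 (4-bromo-2-methoxyphenoxy)triisopropylsilane
Conditions: i-Pr3SiCl, imidazole, DMF, 20 °C
Reagents that add atoms: chlorotriisopropylsilane, CC(C)[Si](Cl)(C(C)C)C(C)C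
Why: Phenol silylation; the aryl TIPS ether should survive the later acid, organometallic and hydride steps and is cleaved by fluoride at the end.

**Step 4**
Reactants: 6 (4-bromo-2-methoxyphenoxy)triisopropylsilane
Product: 7 [3-methoxy-4-(TIPS-oxy)phenyl]boronic acid
Conditions: B2(OH)4, Pd(OAc)2 (cat.), XPhos, KOAc, EtOH, 80 °C
Reagents that add atoms: tetrahydroxydiboron, OB(O)B(O)O
Why: Miyaura-type borylation with tetrahydroxydiboron under zerovalent palladium catalysis gives the free boronic acid directly.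

**Step 5**
Reactants: 4 6-bromo-8-methoxy-4H-chromen-4-one; 7 [3-methoxy-4-(TIPS-oxy)phenyl]boronic acid
Product: 8 (2S)-6-bromo-8-methoxy-2-Ar-chroman-4-one
Conditions: Pd(OCOCF3)2 (5 mol %), (R)-t-BuPyOx (6 mol %), NH4PF6, H2O, ClCH2CH2Cl, 60 °C
Reagents that add atoms: none
Why: Enantioselective conjugate addition of an arylpalladium species (divalent palladium, pyridine-oxazoline ligand) to the chromone C2=C3 bond sets C2 (S) under ligand control, and divalent palladium should leave the aryl bromide untouched.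

**Step 6**
Reactants: 8 (2S)-6-bromo-8-methoxy-2-Ar-chroman-4-one
Product: 12 methyl (2S,3S)-5-bromo-7-methoxy-2-Ar-2,3-dihydrobenzofuran-3-carboxylate (2,3-trans), via enol ether 9 (not isolated), via iodane 10 (not isolated), via orthoester 11 (not isolated)
Conditions: PhI(OAc)2 (1.2 equiv), H2SO4 (cat.), HC(OMe)3/MeOH, 20 °C; H2O, then aq. NaHCO3
Reagents that add atoms: trimethyl orthoformate, COC(OC)OC; methanol, CO; water, O
Why: Acid and HC(OMe)3 turn the C4 ketone into the 4-methoxy-2H-chromene 9, whose C3 is attacked by PhI(OAc)2 on the face anti to the C2 aryl group while methanol caps C4 (trans iodane ketal 10); arene carbon C4a then shifts from C4 to C3 with loss of iodobenzene, and C4 leaves the ring as a dimethoxycarbenium ion that is trapped as orthoester 11 and hydrolysed to the methyl ester on work-up. The closest known reaction type is the oxidative 1,2-aryl-shift ring contraction of flavanones by trivalent iodine or Tl(NO3)3, a semipinacol-type rearrangement of an α-iodanyl ketal. The five-membered ring O1–C2–C3–C3a–C7a closes by this 1,2-shift: the C3–C3a bond forms as C4–C4a breaks, so the six-membered pyranone contracts by one carbon and no ring atom is added. The new stereocentre C3 is controlled by C2, since anti attack of the iodane followed by migration with inversion places the ester carbon trans to the aryl group (also the thermodynamic arrangement), while C2 is not touched and stays S. The step needs migration of the ring-fused carbon C4a in preference to the C2 aryl group (isoflavone pathway) and to elimination (flavone), and it needs the benzylic C2–O bond not to ionise. The equatorial C2 aryl group holds the C3–I bond equatorial and antiperiplanar only to the ring bond C4–C4a, the two methoxy groups on C4 stabilise the cation left behind, and the silyl cap on the para oxygen makes the C2 aryl group a poorer migrating and ionising group.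

**Step 7**
Reactants: 12 methyl (2S,3S)-5-bromo-7-methoxy-2-Ar-2,3-dihydrobenzofuran-3-carboxylate
Product: 13 [(2S,3S)-7-methoxy-3-(methoxycarbonyl)-2-Ar-2,3-dihydrobenzofuran-5-yl]boronic acid
Conditions: B2(OH)4, Pd(OAc)2 (cat.), XPhos, KOAc, MeOH, 65 °C
Reagents that add atoms: tetrahydroxydiboron, OB(O)B(O)O
Why: Same Miyaura-type borylation as in step 4; acetate is too weak a base to epimerise or ring-open the trans ester, and methanol avoids ester exchange.

**Step 8**
Reactants: 13 [(2S,3S)-7-methoxy-3-(methoxycarbonyl)-2-Ar-2,3-dihydrobenzofuran-5-yl]boronic acid; 4 6-bromo-8-methoxy-4H-chromen-4-one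
Product: 14 methyl (2S,3S)-5-[(2R)-6-bromo-8-methoxy-4-oxochroman-2-yl]-7-methoxy-2-Ar-2,3-dihydrobenzofuran-3-carboxylate
Conditions: Pd(OCOCF3)2 (5 mol %), (S)-t-BuPyOx (6 mol %), NH4PF6, H2O, ClCH2CH2Cl, 60 °C
Reagents that add atoms: none
Why: Second enantioselective conjugate addition as in step 5, now with the enantiomeric ligand, so the new flavanone C2 is set R by the catalyst while the remote centres of 13 take no part.

**Step 9**
Reactants: 14 methyl (2S,3S)-5-[(2R)-6-bromo-8-methoxy-4-oxochroman-2-yl]-7-methoxy-2-Ar-2,3-dihydrobenzofuran-3-carboxylate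
Product: 18 methyl (2R,3R)-5-bromo-7-methoxy-2-[(2S,3S)-7-methoxy-3-(methoxycarbonyl)-2-Ar-2,3-dihydrobenzofuran-5-yl]-2,3-dihydrobenzofuran-3-carboxylate, via enol ether 15 (not isolated), via iodane 16 (not isolated), via orthoester 17 (not isolated)
Conditions: PhI(OAc)2 (1.2 equiv), H2SO4 (cat.), HC(OMe)3/MeOH, 20 °C; H2O, then aq. NaHCO3
Reagents that add atoms: trimethyl orthoformate, COC(OC)OC; methanol, CO; water, O
Why: Same oxidative 1,2-aryl-shift ring contraction as in step 6 builds the middle dihydrobenzofuran, with C3 set trans to the 2R aryl-bearing carbon by anti iodination and migration with inversion.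

**Step 10**
Reactants: 18 the bromo diester
Product: 19 [(2R,3S)-5-bromo-2-[(2S,3R)-3-(hydroxymethyl)-7-methoxy-2-Ar-2,3-dihydrobenzofuran-5-yl]-7-methoxy-2,3-dihydrobenzofuran-3-yl]methanol
Conditions: i-Bu2AlH (6 equiv), CH2Cl2, −78 → 0 °C; Rochelle salt
Reagents that add atoms: none
Why: Hydride reduction of both esters to the primary alcohols should spare the aryl bromide and the aryl silyl ether and removes the epimerisable ester positions.

**Step 11**
Reactants: 19 the bromo diol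
Product: 20 the bis(TIPS) ether of 19 (both CH2OH groups as CH2O-TIPS)
Conditions: i-Pr3SiCl, imidazole, DMAP (cat.), DMF, 40 °C
Reagents that add atoms: chlorotriisopropylsilane, CC(C)[Si](Cl)(C(C)C)C(C)C
Why: Silylation of the two primary alcohols makes the bromide fit for halogen–lithium exchange.

**Step 12**
Reactants: 21 di-tert-butyl malonate; 22 (R)-epichlorohydrin
Product: 23 tert-butyl (1R,5R)-2-oxo-3-oxabicyclo[3.1.0]hexane-1-carboxylate
Conditions: KOt-Bu (1 equiv), t-BuOH, 50 °C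
Reagents that add atoms: none
Why: The malonate anion opens the epoxide at CH2, the alkoxide re-forms an epoxide by displacing chloride, 3-exo-tet opening with inversion gives the cyclopropane and the liberated alkoxide lactonises, so the epichlorohydrin centre becomes C5 (the known malonate–epichlorohydrin cyclopropanation).

**Step 13**
Reactants: 6 (4-bromo-2-methoxyphenoxy)triisopropylsilane; 23 tert-butyl (1R,5R)-2-oxo-3-oxabicyclo[3.1.0]hexane-1-carboxylate
Product: 25 tert-butyl (3R,4R)-4-[3-methoxy-4-(TIPS-oxy)benzyl]-2-oxotetrahydrofuran-3-carboxylate (3,4-trans), via arylmagnesium bromide 24 (not isolated)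
Conditions: Mg, THF, 40 °C; then CuI (10 mol %), 23, THF, −30 → 0 °C; 1 M HCl
Reagents that add atoms: none
Why: Copper-catalysed homoconjugate opening of the doubly activated cyclopropane at its CH2 by the aryl Grignard reagent leaves C5 untouched, which becomes the benzyl-bearing carbon (R).

**Step 14**
Reactants: 25 the tert-butyl ester lactone
Product: 27 (4R)-4-[3-methoxy-4-(TIPS-oxy)benzyl]dihydrofuran-2(3H)-one, via carboxylic acid 26 (not isolated)
Conditions: CF3CO2H, CH2Cl2, 20 °C; evaporate; PhMe, 110 °C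
Reagents that add atoms: none
Why: Acidolysis of the tert-butyl ester and thermal decarboxylation of the β-carboxy lactone avoid the basic or halide conditions that could cleave the aryl silyl ether.

**Step 15**
Reactants: 27 (4R)-4-[3-methoxy-4-(TIPS-oxy)benzyl]dihydrofuran-2(3H)-one
Product: 29 (3S,4R)-4-[3-methoxy-4-(TIPS-oxy)benzyl]-3-[(TIPS-oxy)methyl]dihydrofuran-2(3H)-one (3,4-trans), via lithium enolate 28 (not isolated)
Conditions: LiN(i-Pr)2, THF, −78 °C; then i-Pr3SiOCH2Cl, −78 → −40 °C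
Reagents that add atoms: (triisopropylsiloxy)methyl chloride, ClCO[Si](C(C)C)(C(C)C)C(C)C
Why: C-alkylation of the lactone enolate by an α-chloro ether anti to the benzyl group installs the future CH2OH carbon already silylated; the configuration of this carbon is erased in step 17.

**Step 16**
Reactants: 20 the tris(TIPS) aryl bromide; 29 the trans lactone
Product: 31 (2S,3R)-4-hydroxy-3-[3-methoxy-4-(TIPS-oxy)benzyl]-2-[(TIPS-oxy)methyl]-1-(aryl of 20)butan-1-one (in equilibrium with its cyclic hemiketal), via aryllithium 30 (not isolated)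
Conditions: 20, t-BuLi (2.0 equiv), THF, −78 °C; then 29, −78 °C; AcOH, −78 °C
Reagents that add atoms: none
Why: Bromine–lithium exchange and single addition of the aryllithium to the lactone carbonyl (as in C-aryl glycoside synthesis) stop at the tetrahedral lithium alkoxide, which is stable at −78 °C.

**Step 17**
Reactants: 31 the γ-hydroxy ketone
Product: 32 (4R)-2-(aryl of 20)-4-[3-methoxy-4-(TIPS-oxy)benzyl]-3-[(TIPS-oxy)methyl]-4,5-dihydrofuran
Conditions: PPTS (10 mol %), 4 Å MS, PhMe, 60 °C; Et3N quench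
Reagents that add atoms: none
Why: Acid-catalysed cyclodehydration of a γ-hydroxy aryl ketone gives the 2-aryl-4,5-dihydrofuran, since C3 carries the only β-hydrogen of the oxocarbenium ion.

**Step 18**
Reactants: 32 the 4,5-dihydrofuran
Product: 33 (2R,3R,4R)-2-(aryl of 20)-4-[3-methoxy-4-(TIPS-oxy)benzyl]-3-[(TIPS-oxy)methyl]tetrahydrofuran (all-cis; the pentakis(TIPS) ether of the target)
Conditions: H2 (5 bar), 5% Rh/Al2O3, EtOAc, Et3N (1%), 20 °C
Reagents that add atoms: none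
Why: Syn addition of hydrogen to the C2=C3 enol ether bond from the face opposite the C4 benzyl group sets C2 and C3 at once, both cis to C4 (heterogeneous hydrogenation of a cyclic enol ether, as for C-aryl glycals); rhodium on alumina is chosen for its low tendency to cleave benzylic C–O bonds.

**Step 19**
Reactants: 33 the pentakis(TIPS) ether
Product: 34 CNP0395728.1
Conditions: Bu4NF (6 equiv), AcOH (6 equiv), THF, 0 → 20 °C
Reagents that add atoms: none
Why: Fluoride cleaves the two aryl and three alkyl silyl ethers in one operation, and the acetic acid buffer prevents phenoxide-driven opening of the para-hydroxybenzylic ethers.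

**Compound list**
1 | 1-(2-hydroxy-3-methoxyphenyl)ethan-1-one | CC(=O)c1cccc(OC)c1O | starting material
2 | 1-(5-bromo-2-hydroxy-3-methoxyphenyl)ethan-1-one | CC(=O)c1cc(Br)cc(OC)c1O | intermediate
3 | (E)-1-(5-bromo-2-hydroxy-3-methoxyphenyl)-3-(dimethylamino)prop-2-en-1-one | CN(C)/C=C/C(=O)c1cc(Br)cc(OC)c1O | intermediate
4 | 6-bromo-8-methoxy-4H-chromen-4-one | O=c1ccoc2c(OC)cc(Br)cc12 | intermediate
5 | 4-bromo-2-methoxyphenol | COc1cc(Br)ccc1O | starting material
6 | (4-bromo-2-methoxyphenoxy)triisopropylsilane | COc1cc(Br)ccc1O[Si](C(C)C)(C(C)C)C(C)C | intermediate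
7 | [3-methoxy-4-(TIPS-oxy)phenyl]boronic acid | COc1cc(B(O)O)ccc1O[Si](C(C)C)(C(C)C)C(C)C | intermediate
8 | (2S)-6-bromo-8-methoxy-2-Ar-chroman-4-one | O=C1C[C@@H](c2ccc(O[Si](C(C)C)(C(C)C)C(C)C)c(OC)c2)Oc2c(OC)cc(Br)cc12 | intermediate
9 | (2S)-6-bromo-4,8-dimethoxy-2-Ar-2H-chromene | COC1=C[C@@H](c2ccc(O[Si](C(C)C)(C(C)C)C(C)C)c(OC)c2)Oc2c(OC)cc(Br)cc12 | intermediate
10 | 2,3-trans-(2R)-3-[acetoxy(phenyl)iodanyl]-6-bromo-4,4,8-trimethoxy-2-Ar-chromane | COC1(OC)[C@H]([I](OC(C)=O)c2ccccc2)[C@@H](c2ccc(O[Si](C(C)C)(C(C)C)C(C)C)c(OC)c2)Oc2c(OC)cc(Br)cc12 | intermediate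
11 | (2S,3S)-5-bromo-7-methoxy-2-Ar-3-(trimethoxymethyl)-2,3-dihydrobenzofuran | Brc1cc(OC)c2c(c1)[C@H](C(OC)(OC)OC)[C@@H](c1ccc(O[Si](C(C)C)(C(C)C)C(C)C)c(OC)c1)O2 | intermediate
12 | methyl (2S,3S)-5-bromo-7-methoxy-2-Ar-2,3-dihydrobenzofuran-3-carboxylate | Brc1cc(OC)c2c(c1)[C@H](C(=O)OC)[C@@H](c1ccc(O[Si](C(C)C)(C(C)C)C(C)C)c(OC)c1)O2 | intermediate
13 | [(2S,3S)-7-methoxy-3-(methoxycarbonyl)-2-Ar-2,3-dihydrobenzofuran-5-yl]boronic acid | OB(O)c1cc(OC)c2c(c1)[C@H](C(=O)OC)[C@@H](c1ccc(O[Si](C(C)C)(C(C)C)C(C)C)c(OC)c1)O2 | intermediate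
14 | methyl (2S,3S)-5-[(2R)-6-bromo-8-methoxy-4-oxochroman-2-yl]-7-methoxy-2-Ar-2,3-dihydrobenzofuran-3-carboxylate | O=C1C[C@H](c3cc(OC)c4c(c3)[C@H](C(=O)OC)[C@@H](c3ccc(O[Si](C(C)C)(C(C)C)C(C)C)c(OC)c3)O4)Oc2c(OC)cc(Br)cc12 | intermediate
15 | methyl (2S,3S)-5-[(2R)-6-bromo-4,8-dimethoxy-2H-chromen-2-yl]-7-methoxy-2-Ar-2,3-dihydrobenzofuran-3-carboxylate | COC1=C[C@H](c3cc(OC)c4c(c3)[C@H](C(=O)OC)[C@@H](c3ccc(O[Si](C(C)C)(C(C)C)C(C)C)c(OC)c3)O4)Oc2c(OC)cc(Br)cc12 | intermediate
16 | 2,3-trans iodane ketal of 14 (C3 acetoxy(phenyl)iodanyl, C4 dimethyl ketal, C2 S) | COC1(OC)[C@@H]([I](OC(C)=O)c2ccccc2)[C@H](c3cc(OC)c4c(c3)[C@H](C(=O)OC)[C@@H](c3ccc(O[Si](C(C)C)(C(C)C)C(C)C)c(OC)c3)O4)Oc2c(OC)cc(Br)cc12 | intermediate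
17 | methyl (2S,3S)-5-[(2R,3R)-5-bromo-7-methoxy-3-(trimethoxymethyl)-2,3-dihydrobenzofuran-2-yl]-7-methoxy-2-Ar-2,3-dihydrobenzofuran-3-carboxylate | Brc1cc(OC)c2c(c1)[C@@H](C(OC)(OC)OC)[C@H](c3cc(OC)c4c(c3)[C@H](C(=O)OC)[C@@H](c3ccc(O[Si](C(C)C)(C(C)C)C(C)C)c(OC)c3)O4)O2 | intermediate
18 | methyl (2R,3R)-5-bromo-7-methoxy-2-[(2S,3S)-7-methoxy-3-(methoxycarbonyl)-2-Ar-2,3-dihydrobenzofuran-5-yl]-2,3-dihydrobenzofuran-3-carboxylate | Brc1cc(OC)c2c(c1)[C@@H](C(=O)OC)[C@H](c3cc(OC)c4c(c3)[C@H](C(=O)OC)[C@@H](c3ccc(O[Si](C(C)C)(C(C)C)C(C)C)c(OC)c3)O4)O2 | intermediate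
19 | [(2R,3S)-5-bromo-2-[(2S,3R)-3-(hydroxymethyl)-7-methoxy-2-Ar-2,3-dihydrobenzofuran-5-yl]-7-methoxy-2,3-dihydrobenzofuran-3-yl]methanol | Brc1cc(OC)c2c(c1)[C@@H](CO)[C@H](c3cc(OC)c4c(c3)[C@H](CO)[C@@H](c3ccc(O[Si](C(C)C)(C(C)C)C(C)C)c(OC)c3)O4)O2 | intermediate
20 | bis(TIPS) ether of 19 (tris(TIPS) aryl bromide; middle unit 2R,3S; terminal unit 2S,3R) | Brc1cc(OC)c2c(c1)[C@@H](CO[Si](C(C)C)(C(C)C)C(C)C)[C@H](c3cc(OC)c4c(c3)[C@H](CO[Si](C(C)C)(C(C)C)C(C)C)[C@@H](c3ccc(O[Si](C(C)C)(C(C)C)C(C)C)c(OC)c3)O4)O2 | intermediate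
21 | di-tert-butyl malonate | CC(C)(C)OC(=O)CC(=O)OC(C)(C)C | starting material
22 | (R)-epichlorohydrin | ClC[C@H]1CO1 | starting material
23 | tert-butyl (1R,5R)-2-oxo-3-oxabicyclo[3.1.0]hexane-1-carboxylate | O=C1OC[C@@H]2C[C@]12C(=O)OC(C)(C)C | intermediate
24 | [3-methoxy-4-(TIPS-oxy)phenyl]magnesium bromide | COc1cc([Mg]Br)ccc1O[Si](C(C)C)(C(C)C)C(C)C | intermediate
25 | tert-butyl (3R,4R)-4-[3-methoxy-4-(TIPS-oxy)benzyl]-2-oxotetrahydrofuran-3-carboxylate | COc1cc(C[C@H]2COC(=O)[C@@H]2C(=O)OC(C)(C)C)ccc1O[Si](C(C)C)(C(C)C)C(C)C | intermediate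
26 | (3S,4R)-4-[3-methoxy-4-(TIPS-oxy)benzyl]-2-oxotetrahydrofuran-3-carboxylic acid | COc1cc(C[C@H]2COC(=O)[C@@H]2C(=O)O)ccc1O[Si](C(C)C)(C(C)C)C(C)C | intermediate
27 | (4R)-4-[3-methoxy-4-(TIPS-oxy)benzyl]dihydrofuran-2(3H)-one | COc1cc(C[C@H]2COC(=O)C2)ccc1O[Si](C(C)C)(C(C)C)C(C)C | intermediate
28 | lithium enolate of 27 | COc1cc(C[C@H]2COC(O[Li])=C2)ccc1O[Si](C(C)C)(C(C)C)C(C)C | intermediate
29 | (3S,4R)-4-[3-methoxy-4-(TIPS-oxy)benzyl]-3-[(TIPS-oxy)methyl]dihydrofuran-2(3H)-one | COc1cc(C[C@H]2COC(=O)[C@@H]2CO[Si](C(C)C)(C(C)C)C(C)C)ccc1O[Si](C(C)C)(C(C)C)C(C)C | intermediate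
30 | aryllithium from 20 (Li in place of Br) | [Li]c1cc(OC)c2c(c1)[C@@H](CO[Si](C(C)C)(C(C)C)C(C)C)[C@H](c3cc(OC)c4c(c3)[C@H](CO[Si](C(C)C)(C(C)C)C(C)C)[C@@H](c3ccc(O[Si](C(C)C)(C(C)C)C(C)C)c(OC)c3)O4)O2 | intermediate
31 | (2S,3R)-4-hydroxy-3-[3-methoxy-4-(TIPS-oxy)benzyl]-2-[(TIPS-oxy)methyl]-1-(aryl of 20)butan-1-one | COc1cc(C[C@@H](CO)[C@@H](CO[Si](C(C)C)(C(C)C)C(C)C)C(=O)c3cc(OC)c4c(c3)[C@@H](CO[Si](C(C)C)(C(C)C)C(C)C)[C@H](c3cc(OC)c5c(c3)[C@H](CO[Si](C(C)C)(C(C)C)C(C)C)[C@@H](c3ccc(O[Si](C(C)C)(C(C)C)C(C)C)c(OC)c3)O5)O4)ccc1O[Si](C(C)C)(C(C)C)C(C)C | intermediate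
32 | (4R)-2-(aryl of 20)-4-[3-methoxy-4-(TIPS-oxy)benzyl]-3-[(TIPS-oxy)methyl]-4,5-dihydrofuran | COc1cc(C[C@H]2COC(c3cc(OC)c4c(c3)[C@@H](CO[Si](C(C)C)(C(C)C)C(C)C)[C@H](c3cc(OC)c5c(c3)[C@H](CO[Si](C(C)C)(C(C)C)C(C)C)[C@@H](c3ccc(O[Si](C(C)C)(C(C)C)C(C)C)c(OC)c3)O5)O4)=C2CO[Si](C(C)C)(C(C)C)C(C)C)ccc1O[Si](C(C)C)(C(C)C)C(C)C | intermediate
33 | pentakis(TIPS) ether of the target (all-cis (2R,3R,4R)-tetrahydrofuran) | COc1cc(C[C@H]2CO[C@@H](c3cc(OC)c4c(c3)[C@@H](CO[Si](C(C)C)(C(C)C)C(C)C)[C@H](c3cc(OC)c5c(c3)[C@H](CO[Si](C(C)C)(C(C)C)C(C)C)[C@@H](c3ccc(O[Si](C(C)C)(C(C)C)C(C)C)c(OC)c3)O5)O4)[C@H]2CO[Si](C(C)C)(C(C)C)C(C)C)ccc1O[Si](C(C)C)(C(C)C)C(C)C | intermediate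
34 | CNP0395728.1: (2R,3R,4R)-4-(4-hydroxy-3-methoxybenzyl)-3-(hydroxymethyl)tetrahydrofuran whose C2 carries a (2R,3S)-3-(hydroxymethyl)-7-methoxy-2,3-dihydrobenzofuran-5-yl group, itself bearing at C2 a (2S,3R)-3-(hydroxymethyl)-2-(4-hydroxy-3-methoxyphenyl)-7-methoxy-2,3-dihydrobenzofuran-5-yl group | COc1cc(C[C@H]2CO[C@@H](c3cc(OC)c4c(c3)[C@@H](CO)[C@H](c3cc(OC)c5c(c3)[C@H](CO)[C@@H](c3ccc(O)c(OC)c3)O5)O4)[C@H]2CO)ccc1O | target

**Summary**
Total steps: 19. Longest linear sequence: 13 steps (1, 2, 5–11, 16–19; equally 3–11, 16–19).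

**Steps most likely to fail**

Step 6. The benzylic C2–O bond may ionise or the ring may open under acid, eroding the enantiopurity at C2. The C2 aryl group may shift in competition (isoflavone pathway), or the iodane may simply eliminate to the flavone. Fallback, from 8 back to 12: the same ring is contracted by a Wolff rearrangement instead. Treatment of 8 with LiN(SiMe3)2 in THF at −78 °C and CF3CO2CH2CF3 should give the 3-trifluoroacetyl flavanone F1. Detrifluoroacetylative diazo transfer (MeSO2N3, Et3N, wet MeCN) should give the 3-diazo flavanone F2. Irradiation (Pyrex-filtered mercury lamp) in MeOH should cause C4a to migrate to the carbene carbon C3, and the ketene is captured by methanol to give 12 together with its cis epimer, methyl (2S,3R)-5-bromo-7-methoxy-2-Ar-2,3-dihydrobenzofuran-3-carboxylate F3. DBU in MeOH should equilibrate F3 to the trans ester 12.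

Step 18. Facial selectivity may be poor, the double bond may migrate before reduction, or benzylic and allylic C–O bonds may undergo hydrogenolysis. Fallback, from 29 and 20 back to 33: the stereocentres are set by substrate-controlled reduction of a hemiketal instead of alkene hydrogenation. The enolate of 29 (LiN(i-Pr)2, THF, −78 °C) is protonated from the face anti to the benzyl group with 2,6-di-tert-butyl-4-methylphenol to give the cis lactone (3R,4R)-4-[3-methoxy-4-(TIPS-oxy)benzyl]-3-[(TIPS-oxy)methyl]dihydrofuran-2(3H)-one F4. Addition of aryllithium 30 at −78 °C gives the 3,4-cis cyclic hemiketal F5. Without warming, Et3SiH and BF3·OEt2 in CH2Cl2 at −78 °C deliver hydride to the oxocarbenium ion anti to both ring substituents, as in C-aryl glycoside synthesis, to give 33.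

Step 16. The aryllithium may act as a base and enolise the lactone, the adduct may lose silanolate by β-elimination on warming, or a second addition may occur. Fallback, from 20 and 29 directly to 32: the aryl–C2 bond is made by cross-coupling. Borylation of 20 under the conditions of step 4 should give the boronic acid F6. Lactone 29 with KN(SiMe3)2 and (PhO)2P(O)Cl in THF at −78 °C should give the ketene acetal diphenyl phosphate F7. Suzuki coupling of F6 and F7 (Pd(PPh3)4, Cs2CO3, aqueous DMF, 50 °C; zerovalent palladium) should give dihydrofuran 32, bypassing 31 and step 17.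

**Further compounds**
F1 | step 6 | (2S)-6-bromo-8-methoxy-2-Ar-3-(trifluoroacetyl)chroman-4-one | O=C1C(C(=O)C(F)(F)F)[C@@H](c2ccc(O[Si](C(C)C)(C(C)C)C(C)C)c(OC)c2)Oc2c(OC)cc(Br)cc12
F2 | step 6 | 6-bromo-3-diazo-8-methoxy-2-Ar-chroman-4-one (C2 as in 8) | O=C1C(=[N+]=[N-])[C@@H](c2ccc(O[Si](C(C)C)(C(C)C)C(C)C)c(OC)c2)Oc2c(OC)cc(Br)cc12
F3 | step 6 | methyl (2S,3R)-5-bromo-7-methoxy-2-Ar-2,3-dihydrobenzofuran-3-carboxylate (cis) | Brc1cc(OC)c2c(c1)[C@@H](C(=O)OC)[C@@H](c1ccc(O[Si](C(C)C)(C(C)C)C(C)C)c(OC)c1)O2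
F4 | step 18 | (3R,4R)-4-[3-methoxy-4-(TIPS-oxy)benzyl]-3-[(TIPS-oxy)methyl]dihydrofuran-2(3H)-one (cis) | COc1cc(C[C@H]2COC(=O)[C@H]2CO[Si](C(C)C)(C(C)C)C(C)C)ccc1O[Si](C(C)C)(C(C)C)C(C)C
F5 | step 18 | 3,4-cis-2-(aryl of 20)-2-hydroxy-4-[3-methoxy-4-(TIPS-oxy)benzyl]-3-[(TIPS-oxy)methyl]tetrahydrofuran (anomer mixture) | COc1cc(C[C@H]2COC(O)(c3cc(OC)c4c(c3)[C@@H](CO[Si](C(C)C)(C(C)C)C(C)C)[C@H](c3cc(OC)c5c(c3)[C@H](CO[Si](C(C)C)(C(C)C)C(C)C)[C@@H](c3ccc(O[Si](C(C)C)(C(C)C)C(C)C)c(OC)c3)O5)O4)[C@H]2CO[Si](C(C)C)(C(C)C)C(C)C)ccc1O[Si](C(C)C)(C(C)C)C(C)C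
F6 | step 16 | boronic acid from 20 (B(OH)2 in place of Br) | OB(O)c1cc(OC)c2c(c1)[C@@H](CO[Si](C(C)C)(C(C)C)C(C)C)[C@H](c3cc(OC)c4c(c3)[C@H](CO[Si](C(C)C)(C(C)C)C(C)C)[C@@H](c3ccc(O[Si](C(C)C)(C(C)C)C(C)C)c(OC)c3)O4)O2
F7 | step 16 | (4R)-4-[3-methoxy-4-(TIPS-oxy)benzyl]-3-[(TIPS-oxy)methyl]-4,5-dihydrofuran-2-yl diphenyl phosphate | COc1cc(C[C@H]2COC(OP(=O)(Oc3ccccc3)Oc3ccccc3)=C2CO[Si](C(C)C)(C(C)C)C(C)C)ccc1O[Si](C(C)C)(C(C)C)C(C)C
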